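## Retrosynthetic overview

1. The target comes from fluoride removal of three aryl silyl ethers. The (E)-styrene C6=C7 is cut by cross-metathesis into a terminal alkene and commercial 4-silyloxystyrene, and the acetate comes from the (R)-hept-6-en-3-ol.
2. Key disconnection C3–C4: the carbinol carbon C3, normally an acceptor (aldehyde) carbon, is used as a donor. It is the sparteine-complexed α-lithio carbamate (a chiral α-oxy carbanion) and is joined to the boron-bound donor carbon of but-3-enyl pinacol boronate by 1,2-metallate shift. C–B oxidation gives the alcohol, and (+)-sparteine sets the only stereocenter in this step.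
3. The carbamate comes from the 3-arylpropanol, and this from dihydrocaffeic acid by silylation and borane reduction.
4. No ring is formed; both benzene rings are bought in.

Assumption: the SMILES is read as the (3R,6E) isomer, and (+)-sparteine is taken as commercially available.

Abbreviations: TIPS = triisopropylsilyl, TBS = tert-butyldimethylsilyl, pin = pinacolato.

## Route

**Step 1**
Reactants: 1 3-(3,4-dihydroxyphenyl)propanoic acid
Product: 3 3-[3,4-bis(triisopropylsilyloxy)phenyl]propanoic acid, via tris-silylated ester 2 (not isolated)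
Conditions: TIPSCl (3.5 equiv), imidazole (7 equiv), DMF, 40 °C, 16 h; then K2CO3 (1.5 equiv), MeOH/THF/H2O, rt, 1 h; 1 M HCl to pH 4
Reagents that add atoms: triisopropylsilyl chloride, CC(C)[Si](Cl)(C(C)C)C(C)C
Why: Exhaustive O-silylation (silyl chloride/imidazole) followed by selective solvolysis of the labile silyl ester leaves the two hindered aryl TIPS ethers, chosen because they withstand s-BuLi and alkaline peroxide later and come off with fluoride at the end.

**Step 2**
Reactants: 3 3-[3,4-bis(triisopropylsilyloxy)phenyl]propanoic acid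
Product: 4 3-[3,4-bis(triisopropylsilyloxy)phenyl]propan-1-ol
Conditions: BH3·THF (2.5 equiv), THF, 0 °C → rt, 4 h; MeOH quench
Reagents that add atoms: none
Why: Borane reduces a free carboxylic acid through its acyloxyborane (chemoselective carboxylic acid reduction) and leaves aryl silyl ethers alone.

**Step 3**
Reactants: 4 3-[3,4-bis(triisopropylsilyloxy)phenyl]propan-1-ol
Product: 5 3-[3,4-bis(triisopropylsilyloxy)phenyl]propyl N,N-diisopropylcarbamate
Conditions: iPr2NCOCl (1.3 equiv), Et3N (1.5 equiv), DMAP (10 mol %), CH2Cl2, reflux, 24 h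
Reagents that add atoms: N,N-diisopropylcarbamoyl chloride, CC(C)N(C(C)C)C(=O)Cl
Why: O-Carbamoylation of the primary alcohol (nucleophilic acyl substitution) installs the hindered carbamate that directs the α-lithiation and later acts as the leaving group.

**Step 4**
Reactants: 5 3-[3,4-bis(triisopropylsilyloxy)phenyl]propyl N,N-diisopropylcarbamate; 6 2-(but-3-en-1-yl)-4,4,5,5-tetramethyl-1,3,2-dioxaborolane
Product: 10 (3R)-1-[3,4-bis(triisopropylsilyloxy)phenyl]hept-6-en-3-ol, via (R)-α-lithio carbamate 7 (not isolated), via lithium boronate complex 8 (not isolated), via (R)-secondary pinacol boronic ester 9 (not isolated)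
Conditions: s-BuLi (1.3 equiv), (+)-sparteine (1.3 equiv), Et2O, −78 °C, 5 h; 6 (1.6 equiv), −78 °C, 1 h; MgBr2·OEt2 (1.5 equiv), −78 °C → reflux, 16 h; then 2 M NaOH, 30% H2O2, THF, 0 °C, 1–2 h
Reagents that add atoms: hydrogen peroxide, OO
Why: s-BuLi/(+)-sparteine removes the pro-R α-hydrogen of the carbamate (Hoppe asymmetric deprotonation) to give a configurationally stable α-oxy carbanion, the reversed-polarity form of the carbinol carbon, which adds to boron with retention; the butenyl group then shifts from boron to carbon with inversion and loss of the carbamate (lithiation–borylation, Matteson-type 1,2-metallate rearrangement), and stereoretentive C–B oxidation gives the (R)-alcohol, typically about 97:3 er for primary carbamates.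

**Step 5**
Reactants: 10 (3R)-1-[3,4-bis(triisopropylsilyloxy)phenyl]hept-6-en-3-ol
Product: 11 (3R)-1-[3,4-bis(triisopropylsilyloxy)phenyl]hept-6-en-3-yl acetate
Conditions: Ac2O (1.5 equiv), Et3N (2 equiv), DMAP (5 mol %), CH2Cl2, 0 °C → rt, 2 h
Reagents that add atoms: acetic anhydride, CC(=O)OC(C)=O
Why: DMAP-catalysed acylation of the secondary alcohol (Steglich-type acetylation) does not break the C–O bond, so the stereocenter is untouched.

**Step 6**
Reactants: 11 (3R)-1-[3,4-bis(triisopropylsilyloxy)phenyl]hept-6-en-3-yl acetate; 12 tert-butyldimethyl(4-vinylphenoxy)silane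
Product: 13 (3R,6E)-1-[3,4-bis(triisopropylsilyloxy)phenyl]-7-[4-(tert-butyldimethylsilyloxy)phenyl]hept-6-en-3-yl acetate
Conditions: 12 (3 equiv), second-generation Grubbs catalyst RuCl2(=CHPh)(PCy3)(H2IMes) (5 mol %), CH2Cl2, 40 °C, 16 h
Reagents that add atoms: none
Why: Ruthenium-catalysed olefin cross-metathesis of an unhindered terminal alkene with an excess of an electron-rich styrene gives the conjugated disubstituted alkene under thermodynamic control (E typically above 20:1) with loss of ethene.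

**Step 7**
Reactants: 13 (3R,6E)-1-[3,4-bis(triisopropylsilyloxy)phenyl]-7-[4-(tert-butyldimethylsilyloxy)phenyl]hept-6-en-3-yl acetate
Product: 14 (3R,6E)-1-(3,4-dihydroxyphenyl)-7-(4-hydroxyphenyl)hept-6-en-3-yl acetate
Conditions: Bu4NF (3.6 equiv), AcOH (3.6 equiv), THF, 0 °C → rt, 2 h, argon
Reagents that add atoms: none
Why: Fluoride cleaves the three aryl Si–O bonds (fluoride-mediated desilylation) while the AcOH buffer protonates each phenoxide at once, so the secondary acetate is neither cleaved nor transferred and the catechol is not left as an oxidisable anion.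

## Compound list

1 | 3-(3,4-dihydroxyphenyl)propanoic acid (dihydrocaffeic acid) | OC(=O)CCc1ccc(O)c(O)c1 | starting material
2 | triisopropylsilyl 3-[3,4-bis(triisopropylsilyloxy)phenyl]propanoate | CC(C)[Si](C(C)C)(C(C)C)OC(=O)CCc1ccc(O[Si](C(C)C)(C(C)C)C(C)C)c(O[Si](C(C)C)(C(C)C)C(C)C)c1 | intermediate
3 | 3-[3,4-bis(triisopropylsilyloxy)phenyl]propanoic acid | OC(=O)CCc1ccc(O[Si](C(C)C)(C(C)C)C(C)C)c(O[Si](C(C)C)(C(C)C)C(C)C)c1 | intermediate
4 | 3-[3,4-bis(triisopropylsilyloxy)phenyl]propan-1-ol | OCCCc1ccc(O[Si](C(C)C)(C(C)C)C(C)C)c(O[Si](C(C)C)(C(C)C)C(C)C)c1 | intermediate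
5 | 3-[3,4-bis(triisopropylsilyloxy)phenyl]propyl N,N-diisopropylcarbamate | CC(C)N(C(C)C)C(=O)OCCCc1ccc(O[Si](C(C)C)(C(C)C)C(C)C)c(O[Si](C(C)C)(C(C)C)C(C)C)c1 | intermediate
6 | 2-(but-3-en-1-yl)-4,4,5,5-tetramethyl-1,3,2-dioxaborolane | C=CCCB1OC(C)(C)C(C)(C)O1 | starting material
7 | (1R)-3-[3,4-bis(triisopropylsilyloxy)phenyl]-1-lithiopropyl N,N-diisopropylcarbamate, present as its (+)-sparteine complex | CC(C)N(C(C)C)C(=O)O[C@H]([Li])CCc1ccc(O[Si](C(C)C)(C(C)C)C(C)C)c(O[Si](C(C)C)(C(C)C)C(C)C)c1 | intermediate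
8 | lithium (but-3-en-1-yl)[(1R)-3-[3,4-bis(triisopropylsilyloxy)phenyl]-1-(N,N-diisopropylcarbamoyloxy)propyl](pinacolato)borate | CC(C)N(C(C)C)C(=O)O[C@H]([B-]1(CCC=C)OC(C)(C)C(C)(C)O1)CCc1ccc(O[Si](C(C)C)(C(C)C)C(C)C)c(O[Si](C(C)C)(C(C)C)C(C)C)c1.[Li+] | intermediate
9 | 2-[(3R)-1-[3,4-bis(triisopropylsilyloxy)phenyl]hept-6-en-3-yl]-4,4,5,5-tetramethyl-1,3,2-dioxaborolane | CC1(C)OB(OC1(C)C)[C@H](CCC=C)CCc1ccc(O[Si](C(C)C)(C(C)C)C(C)C)c(O[Si](C(C)C)(C(C)C)C(C)C)c1 | intermediate
10 | (3R)-1-[3,4-bis(triisopropylsilyloxy)phenyl]hept-6-en-3-ol | O[C@H](CCC=C)CCc1ccc(O[Si](C(C)C)(C(C)C)C(C)C)c(O[Si](C(C)C)(C(C)C)C(C)C)c1 | intermediate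
11 | (3R)-1-[3,4-bis(triisopropylsilyloxy)phenyl]hept-6-en-3-yl acetate | CC(=O)O[C@H](CCC=C)CCc1ccc(O[Si](C(C)C)(C(C)C)C(C)C)c(O[Si](C(C)C)(C(C)C)C(C)C)c1 | intermediate
12 | tert-butyldimethyl(4-vinylphenoxy)silane | C=Cc1ccc(O[Si](C)(C)C(C)(C)C)cc1 | starting material
13 | (3R,6E)-1-[3,4-bis(triisopropylsilyloxy)phenyl]-7-[4-(tert-butyldimethylsilyloxy)phenyl]hept-6-en-3-yl acetate | CC(=O)O[C@H](CC/C=C/c1ccc(O[Si](C)(C)C(C)(C)C)cc1)CCc1ccc(O[Si](C(C)C)(C(C)C)C(C)C)c(O[Si](C(C)C)(C(C)C)C(C)C)c1 | intermediate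
14 | (3R,6E)-1-(3,4-dihydroxyphenyl)-7-(4-hydroxyphenyl)hept-6-en-3-yl acetate | CC(=O)O[C@H](CC/C=C/c1ccc(O)cc1)CCc1ccc(O)c(O)c1 | target

## Step count and risks

Total steps: 7. Longest linear sequence: 7 (1 → 3 → 4 → 5 → 10 → 11 → 13 → 14; compounds 6 and 12 are bought).

**Most likely to fail, first: step 4.** s-BuLi may attack the bis-silyloxy arene (ortho-metalation) instead of the α-position, the 1,2-shift may be slow, and the er depends on clean lithiation. The fallback keeps the same kind of bond formation but swaps the roles of the two fragments, so the arene never meets s-BuLi. It sets out from 3 and comes back at 9.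

Acid 3 is esterified with N-hydroxyphthalimide (DIC, DMAP, CH2Cl2) to the redox-active ester 1,3-dioxoisoindolin-2-yl 3-[3,4-bis(triisopropylsilyloxy)phenyl]propanoate F1. Decarboxylative borylation of this ester (Cu(acac)2 cat., B2pin2, LiOH·H2O, MgCl2, dioxane/DMF, rt) gives 2-{2-[3,4-bis(triisopropylsilyloxy)phenyl]ethyl}-4,4,5,5-tetramethyl-1,3,2-dioxaborolane F2. Commercial pent-4-en-1-ol is carbamoylated as in step 3 to pent-4-en-1-yl N,N-diisopropylcarbamate F3. Deprotonation with s-BuLi/(−)-sparteine (Et2O, −78 °C) gives (1S)-1-lithiopent-4-en-1-yl N,N-diisopropylcarbamate F4, which takes up the boronic ester to form the lithium boronate complex lithium {2-[3,4-bis(triisopropylsilyloxy)phenyl]ethyl}[(1S)-1-(N,N-diisopropylcarbamoyloxy)pent-4-en-1-yl](pinacolato)borate F5. Migration of the arylethyl group (MgBr2·OEt2, reflux) gives 9, which is oxidised to 10 as in step 4. The other sparteine enantiomer is needed because the lithiated carbon now carries the other chain.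

**Second: step 6.** Styrene homodimerisation, double-bond migration along the chain and incomplete conversion can erode yield and E purity. The fallback replaces metathesis by a palladium-catalysed oxidative Heck arylation. It sets out from 11 and comes back at 13.

Alkene 11 is treated with commercial [4-(tert-butyldimethylsilyloxy)phenyl]boronic acid, Pd(OAc)2 (10 mol %), 1,2-bis(phenylsulfinyl)ethane (10 mol %), 1,4-benzoquinone (2 equiv) and AcOH in dioxane at rt. The bis-homoallylic acetate oxygen helps steer β-hydride elimination to the linear (E)-styrene 13. New compounds on the way: none F0.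

**Third: step 7.** Fluoride may cleave or transfer the acetate, and the free catechol is air-sensitive when basic. The fallback trades silyl groups for acetates before freeing the phenols. It sets out from 13 and comes back at 14.

Desilylative acetylation of 13 (CsF, Ac2O, DMF, rt) gives the tetraacetate 4-[(3R,6E)-3-acetoxy-7-(4-acetoxyphenyl)hept-6-en-1-yl]-1,2-phenylene diacetate F6. The three aryl acetates, far better acyl donors than the secondary alkyl acetate, are then removed selectively by aminolysis with pyrrolidine (3.2 equiv, MeCN, 0 °C, argon) to give 14.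

## Further compounds

F1 | step 4 | 1,3-dioxoisoindolin-2-yl 3-[3,4-bis(triisopropylsilyloxy)phenyl]propanoate | O=C(CCc1ccc(O[Si](C(C)C)(C(C)C)C(C)C)c(O[Si](C(C)C)(C(C)C)C(C)C)c1)ON1C(=O)c2ccccc2C1=O
F2 | step 4 | 2-{2-[3,4-bis(triisopropylsilyloxy)phenyl]ethyl}-4,4,5,5-tetramethyl-1,3,2-dioxaborolane | CC1(C)OB(CCc2ccc(O[Si](C(C)C)(C(C)C)C(C)C)c(O[Si](C(C)C)(C(C)C)C(C)C)c2)OC1(C)C
F3 | step 4 | pent-4-en-1-yl N,N-diisopropylcarbamate | CC(C)N(C(C)C)C(=O)OCCCC=C
F4 | step 4 | (1S)-1-lithiopent-4-en-1-yl N,N-diisopropylcarbamate, present as its (−)-sparteine complex | CC(C)N(C(C)C)C(=O)O[C@@H]([Li])CCC=C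
F5 | step 4 | lithium {2-[3,4-bis(triisopropylsilyloxy)phenyl]ethyl}[(1S)-1-(N,N-diisopropylcarbamoyloxy)pent-4-en-1-yl](pinacolato)borate | CC(C)N(C(C)C)C(=O)O[C@@H]([B-]1(CCc2ccc(O[Si](C(C)C)(C(C)C)C(C)C)c(O[Si](C(C)C)(C(C)C)C(C)C)c2)OC(C)(C)C(C)(C)O1)CCC=C.[Li+]
F0 | step 6 | none | none
F6 | step 7 | 4-[(3R,6E)-3-acetoxy-7-(4-acetoxyphenyl)hept-6-en-1-yl]-1,2-phenylene diacetate | CC(=O)O[C@H](CC/C=C/c1ccc(OC(C)=O)cc1)CCc1ccc(OC(C)=O)c(OC(C)=O)c1
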